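**Plan**
- Retrosynthesis (ring atoms of the target: C1 alkylidene carbon, C2 CHCl beside CMe2, C3 CMe2, C4 CHBr, C5 CH2, C6 CHCl): the CH2–Br and C2–Cl bonds go back to C–O bonds (C2–O from a C2 ketone). The C6–Cl bond and the C1=CH double bond go back to a Baylis–Hillman alcohol, and the C1–CH bond to an enone plus an aldehyde.
- Enabling feature: quaternary C3 sits between carbonyl carbon C2 and bromine-bearing C4 of the six-membered ring. The C2–C3 and C3–C4 bonds are therefore cut together (a CMe2 carbene unit) and a temporary C2–C4 bond is drawn. This leaves a five-membered ring (C2, C4, C5, C6, C1) carrying a C2=C4 silyl enol ether.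
- Forward: five-membered enol ether → [2+1] addition closes the three-membered ring C2–C3–C4 (bicyclo[3.1.0]hexane) → Br+ at C4 breaks C2–C4 and the six-membered bromoketone appears → enone → side chain at C1 → C6–Cl → C2–Cl → CH2Br.
- Stereochemistry: the C6 silyloxy centre of the (R)-cyclopentenone sends the carbenoid to the opposite face, and invertive bromination turns this into the (4S) C–Br centre. After loss of the silyloxy group, C4–Br directs chloride to the opposite face at C6 and fixes the hydride face at C2; Appel inversion then gives (2S). The E alkene follows from the enone geometry (side chain anti to C=O).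

Key step: step 2

Remark: compound 10 is carried on as a pair of carbinol epimers, because step 6 removes that centre.

**Step 1**
Reactants: 1 (4R)-4-(tert-butyldimethylsilyloxy)cyclopent-2-en-1-one; 2 triethylsilane
Product: 3 (4S)-4-(tert-butyldimethylsilyloxy)-1-(triethylsilyloxy)cyclopent-1-ene
Conditions: Et3SiH (1.2 equiv), RhCl(PPh3)3 (1 mol %), THF, 50 °C
Reagents that add atoms: triethylsilane, CC[SiH](CC)CC
Why: RhCl(PPh3)3-catalysed 1,4-hydrosilylation of an enone with a monohydrosilane puts hydride on C3 and silicon on oxygen, which fixes the enol ether double bond at C1=C2 on the side away from the silyloxy carbon and leaves the existing stereocentre untouched (its descriptor changes from R to S only through the priority rules).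

**Step 2**
Reactants: 3 (4S)-4-(tert-butyldimethylsilyloxy)-1-(triethylsilyloxy)cyclopent-1-ene; 4 2,2-dichloropropane
Product: 5 (1S,3S,5R)-3-(tert-butyldimethylsilyloxy)-6,6-dimethyl-1-(triethylsilyloxy)bicyclo[3.1.0]hexane (cyclopropane anti to the C3 silyloxy group)
Conditions: Me2CCl2 (2 equiv), Zn dust (2 equiv), ZnBr2 (1 equiv), CoBr2 (10 mol %), 2,6-bis[1-(2-tert-butylphenylimino)ethyl]pyridine (10 mol %), THF, 23 °C
Reagents that add atoms: 2,2-dichloropropane, CC(C)(Cl)Cl
Why: Proposed new method: Zn reduces the CoBr2–pyridine-2,6-diimine precatalyst to a low-valent cobalt species that takes up both C–Cl bonds of 4 (Zn as terminal reductant) to form a cobalt isopropylidene carbenoid, which should transfer CMe2 to the electron-rich, sterically open enol ether double bond of 3; the closest known reactions are the cobalt-catalysed reductive dimethylcyclopropanation of 1,3-dienes with 4 and Zn and the Simmons–Smith cyclopropanation of silyl enol ethers, neither of which has been shown for this combination. The three-membered ring closes by [2+1] addition, both new C–C bonds to the carbenoid carbon forming on the same alkene face (concerted, or through a cobaltacyclobutane that eliminates reductively), so only the cis-fused bicyclo[3.1.0]hexane can result. The two new stereocentres (C1 and C5) are set together by the existing C3 silyloxy centre, whose bulky TBS group shields its own face of the cyclopentene so that the carbenoid arrives anti to it. This facial selectivity is the only selectivity required, since 3 has a single C=C bond; the TES enol ether is chosen over TMS so that it survives the Lewis acidic zinc halides.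

**Step 3**
Reactants: 5 (1S,3S,5R)-3-(tert-butyldimethylsilyloxy)-6,6-dimethyl-1-(triethylsilyloxy)bicyclo[3.1.0]hexane; 6 N-bromosuccinimide
Product: 7 (3S,5R)-3-bromo-5-(tert-butyldimethylsilyloxy)-2,2-dimethylcyclohexan-1-one (Br and OTBS trans)
Conditions: NBS (1.05 equiv), NaHCO3, CH2Cl2, −78 to −20 °C; aqueous work-up
Reagents that add atoms: N-bromosuccinimide, O=C1CCC(=O)N1Br
Why: Electrophilic brominative ring opening of a siloxycyclopropane: Br+ attacks the less substituted, hydrogen-bearing cyclopropane carbon from the rear of the ring-fusion bond (inversion, as in the bromination of cyclopropanols) while the oxygen lone pair pushes that bond open and the silyl group is lost, so the five-membered ring grows into the 3-bromo-2,2-dimethylcyclohexanone; rear-side attack at the quaternary CMe2 carbon is sterically closed.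

**Step 4**
Reactants: 7 (3S,5R)-3-bromo-5-(tert-butyldimethylsilyloxy)-2,2-dimethylcyclohexan-1-one
Product: 8 (5S)-5-bromo-6,6-dimethylcyclohex-2-en-1-one
Conditions: p-TsOH·H2O (0.2 equiv), benzene, 60 °C
Reagents that add atoms: none
Why: Acid-catalysed β-elimination of silanol from a β-silyloxy ketone through the only possible enol (the other α-carbon is quaternary) gives the conjugated enone; the bromide has no α-hydrogen on its side and stays, and base is avoided because it could trigger vinylogous loss of HBr from the enone.

**Step 5**
Reactants: 8 (5S)-5-bromo-6,6-dimethylcyclohex-2-en-1-one; 9 (tert-butyldimethylsilyloxy)acetaldehyde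
Product: 10 (5S)-5-bromo-2-[2-(tert-butyldimethylsilyloxy)-1-hydroxyethyl]-6,6-dimethylcyclohex-2-en-1-one (both carbinol epimers)
Conditions: 9 (1.5 equiv), PBu3 (0.2 equiv), PhOH (0.2 equiv), THF, 23 °C
Reagents that add atoms: (tert-butyldimethylsilyloxy)acetaldehyde, O=CCO[Si](C)(C)C(C)(C)C
Why: Morita–Baylis–Hillman reaction: the phosphine adds to the unhindered β-carbon of the enone, the phosphonium enolate adds to the reactive α-oxygenated aldehyde and the phosphine is expelled again after proton transfer; the new carbinol centre is not controlled and need not be.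

**Step 6**
Reactants: 10 (5S)-5-bromo-2-[2-(tert-butyldimethylsilyloxy)-1-hydroxyethyl]-6,6-dimethylcyclohex-2-en-1-one; 11 methanesulfonyl chloride
Product: 13 (2Z,3S,5S)-5-bromo-2-[2-(tert-butyldimethylsilyloxy)ethylidene]-3-chloro-6,6-dimethylcyclohexan-1-one (CH2OTBS anti to C=O, Cl trans to Br), via mesylate 12 (not isolated)
Conditions: MsCl (1.3 equiv), i-Pr2NEt (1.5 equiv), CH2Cl2, −20 to 23 °C; crude product taken directly into step 7
Reagents that add atoms: methanesulfonyl chloride, CS(=O)(=O)Cl
Why: Mesylation followed by SN2′ substitution (conjugate addition of the chloride released from MsCl, then E1cB loss of mesylate), the usual course for Baylis–Hillman mesylates: chloride should add axially to C3 on the face opposite the C5 bromine (trans-3,5 rule for 5-substituted cyclohexenones), and the alkylidene should form with the CH2OTBS group anti to the carbonyl, where the axial chlorine relieves allylic strain.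

**Step 7**
Reactants: 13 (2Z,3S,5S)-5-bromo-2-[2-(tert-butyldimethylsilyloxy)ethylidene]-3-chloro-6,6-dimethylcyclohexan-1-one
Product: 14 (1R,2Z,3S,5S)-5-bromo-2-[2-(tert-butyldimethylsilyloxy)ethylidene]-3-chloro-6,6-dimethylcyclohexan-1-ol (OH cis to Br, trans to Cl)
Conditions: NaBH4, CeCl3·7H2O, MeOH, −78 °C
Reagents that add atoms: none
Why: Luche reduction attacks the carbonyl carbon only (no conjugate hydride addition, which would expel the allylic chloride), and hydride should enter axially from the face opposite the axial methyl group on the neighbouring quaternary carbon, giving the equatorial alcohol cis to bromine.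

**Step 8**
Reactants: 14 (1R,2Z,3S,5S)-5-bromo-2-[2-(tert-butyldimethylsilyloxy)ethylidene]-3-chloro-6,6-dimethylcyclohexan-1-ol; 15 hexachloroacetone
Product: 16 tert-butyl{(2E)-2-[(2S,4S,6S)-4-bromo-2,6-dichloro-3,3-dimethylcyclohexylidene]ethoxy}dimethylsilane
Conditions: PPh3 (1.5 equiv), (Cl3C)2CO (3 equiv), CH2Cl2, −20 to 0 °C
Reagents that add atoms: hexachloroacetone, O=C(C(Cl)(Cl)Cl)C(Cl)(Cl)Cl
Why: Appel-type chlorination with PPh3 and hexachloroacetone, in which chloride displaces the alkoxyphosphonium group from a tight ion pair, is known to convert secondary allylic alcohols into chlorides with inversion and without allylic transposition; it should turn the (1R)-alcohol into the chloride cis to the first chlorine and trans to bromine.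

**Step 9**
Reactants: 16 tert-butyl{(2E)-2-[(2S,4S,6S)-4-bromo-2,6-dichloro-3,3-dimethylcyclohexylidene]ethoxy}dimethylsilane
Product: 17 (2E)-2-[(2S,4S,6S)-4-bromo-2,6-dichloro-3,3-dimethylcyclohexylidene]ethan-1-ol
Conditions: HF·pyridine, THF–pyridine, 0 °C
Reagents that add atoms: none
Why: Fluoride cleavage of the primary silyl ether under mildly acidic, non-basic conditions frees the alcohol without forming an alkoxide that could cyclise onto the neighbouring allylic chloride; no stereocentre is touched.

**Step 10**
Reactants: 17 (2E)-2-[(2S,4S,6S)-4-bromo-2,6-dichloro-3,3-dimethylcyclohexylidene]ethan-1-ol; 18 carbon tetrabromide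
Product: 19 (1E,2S,4S,6S)-4-bromo-1-(2-bromoethylidene)-2,6-dichloro-3,3-dimethylcyclohexane
Conditions: CBr4 (1.3 equiv), PPh3 (1.4 equiv), CH2Cl2, −20 to 0 °C
Reagents that add atoms: carbon tetrabromide, BrC(Br)(Br)Br
Why: Appel bromination: bromide displaces the primary allylic alkoxyphosphonium group by SN2 at low temperature, which should be faster than any exchange at the hindered secondary chlorides and leaves the alkene geometry and all stereocentres as they are.

**Compound list**
1 | (4R)-4-(tert-butyldimethylsilyloxy)cyclopent-2-en-1-one | O=C1C=C[C@H](O[Si](C)(C)C(C)(C)C)C1 | starting material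
2 | triethylsilane | CC[SiH](CC)CC | starting material
3 | (4S)-4-(tert-butyldimethylsilyloxy)-1-(triethylsilyloxy)cyclopent-1-ene | CC[Si](CC)(CC)OC1=CC[C@H](O[Si](C)(C)C(C)(C)C)C1 | intermediate
4 | 2,2-dichloropropane | CC(C)(Cl)Cl | starting material
5 | (1S,3S,5R)-3-(tert-butyldimethylsilyloxy)-6,6-dimethyl-1-(triethylsilyloxy)bicyclo[3.1.0]hexane | CC1(C)[C@H]2C[C@H](O[Si](C)(C)C(C)(C)C)C[C@@]12O[Si](CC)(CC)CC | intermediate
6 | N-bromosuccinimide | O=C1CCC(=O)N1Br | starting material
7 | (3S,5R)-3-bromo-5-(tert-butyldimethylsilyloxy)-2,2-dimethylcyclohexan-1-one | CC1(C)[C@@H](Br)C[C@H](O[Si](C)(C)C(C)(C)C)CC1=O | intermediate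
8 | (5S)-5-bromo-6,6-dimethylcyclohex-2-en-1-one | CC1(C)[C@@H](Br)CC=CC1=O | intermediate
9 | (tert-butyldimethylsilyloxy)acetaldehyde | O=CCO[Si](C)(C)C(C)(C)C | starting material
10 | (5S)-5-bromo-2-[2-(tert-butyldimethylsilyloxy)-1-hydroxyethyl]-6,6-dimethylcyclohex-2-en-1-one (both carbinol epimers) | CC1(C)[C@@H](Br)CC=C(C(O)CO[Si](C)(C)C(C)(C)C)C1=O | intermediate
11 | methanesulfonyl chloride | CS(=O)(=O)Cl | starting material
12 | mesylate of 10, (5S)-5-bromo-2-[2-(tert-butyldimethylsilyloxy)-1-(methylsulfonyloxy)ethyl]-6,6-dimethylcyclohex-2-en-1-one (both epimers, not isolated) | CC1(C)[C@@H](Br)CC=C(C(OS(C)(=O)=O)CO[Si](C)(C)C(C)(C)C)C1=O | intermediate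
13 | (2Z,3S,5S)-5-bromo-2-[2-(tert-butyldimethylsilyloxy)ethylidene]-3-chloro-6,6-dimethylcyclohexan-1-one | CC1(C)[C@@H](Br)C[C@H](Cl)/C(=C\CO[Si](C)(C)C(C)(C)C)C1=O | intermediate
14 | (1R,2Z,3S,5S)-5-bromo-2-[2-(tert-butyldimethylsilyloxy)ethylidene]-3-chloro-6,6-dimethylcyclohexan-1-ol | CC1(C)[C@@H](Br)C[C@H](Cl)/C(=C\CO[Si](C)(C)C(C)(C)C)[C@H]1O | intermediate
15 | hexachloroacetone | O=C(C(Cl)(Cl)Cl)C(Cl)(Cl)Cl | starting material
16 | tert-butyl{(2E)-2-[(2S,4S,6S)-4-bromo-2,6-dichloro-3,3-dimethylcyclohexylidene]ethoxy}dimethylsilane | CC1(C)[C@@H](Br)C[C@H](Cl)/C(=C\CO[Si](C)(C)C(C)(C)C)[C@@H]1Cl | intermediate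
17 | (2E)-2-[(2S,4S,6S)-4-bromo-2,6-dichloro-3,3-dimethylcyclohexylidene]ethan-1-ol | CC1(C)[C@@H](Br)C[C@H](Cl)/C(=C\CO)[C@@H]1Cl | intermediate
18 | carbon tetrabromide | BrC(Br)(Br)Br | starting material
19 | (1E,2S,4S,6S)-4-bromo-1-(2-bromoethylidene)-2,6-dichloro-3,3-dimethylcyclohexane | CC1(C)[C@@H](Br)C[C@H](Cl)/C(=C\CBr)[C@@H]1Cl | target

**Count and risks**
Total step count: 10. Longest linear sequence: 10 steps (1 to 19).

Step 2 (the step carrying the new-method label) is the most uncertain. The cobalt carbenoid may fail to engage an isolated enol ether double bond, so that propene formation by hydride shift or Lewis-acid cleavage of the enol ether takes over, or the facial discrimination may be modest. The fallback leaves the catalytic cobalt manifold for a different carbene-transfer mechanism: the stoichiometric zinc carbenoid made from ZnEt2 and 2,2-diiodopropane (CH2Cl2, 0 °C). This is a Simmons–Smith-type reagent of the class that routinely cyclopropanates silyl enol ethers and that is known to deliver an isopropylidene unit to allylic ethers. It sets out from 3 and comes back to the route at 5; no further compound arises (entry F0).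

Step 8 is the next most likely to fail. Direct displacement at the carbinol carbon, which is flanked by the quaternary centre, may lose to attack at the exocyclic alkene terminus (allylic transposition) or to ionisation with loss of configuration. The fallback also answers a wrong facial outcome in step 7. It sets out from 13: LiBH(s-Bu)3 (THF, −78 °C) should deliver hydride equatorially, from the face that the small Luche reagent avoids, to give the epimeric (1S,2Z,3S,5S)-5-bromo-2-[2-(tert-butyldimethylsilyloxy)ethylidene]-3-chloro-6,6-dimethylcyclohexan-1-ol F1. SOCl2 converts it into the chlorosulfite F2, and catalytic TiCl4 (CH2Cl2, 0 °C) collapses this with front-side delivery of chloride and retention, a known stereoretentive chlorination of cyclic secondary alcohols that needs no rear-side access. The route is rejoined at 16.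

Step 6 is the third. The kinetically formed exocyclic alkylidene chloride may be isomerised by chloride in a second SN2′ event to the endocyclic enone with the chlorine in the side chain, or the amine may intercept the mesylate. The fallback reverses the order of bond formation and sets out from 8 and 9. TiCl4 (CH2Cl2, −78 °C) adds chloride to C3 anti to bromine and the titanium enolate is trapped by 9 (the chloro-aldol variant of the Baylis–Hillman reaction), giving (3S,5S)-5-bromo-3-chloro-2-[2-(tert-butyldimethylsilyloxy)-1-hydroxyethyl]-6,6-dimethylcyclohexan-1-one F3. Methanesulfonic anhydride and Et3N (−20 °C) give its mesylate F4, and E1cB loss of mesylate returns to the route at 13 with no chloride salt present beside the finished alkylidene ketone.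

Further compounds
F0 | step 2 | none | none
F1 | step 8 | (1S,2Z,3S,5S)-5-bromo-2-[2-(tert-butyldimethylsilyloxy)ethylidene]-3-chloro-6,6-dimethylcyclohexan-1-ol | CC1(C)[C@@H](Br)C[C@H](Cl)/C(=C\CO[Si](C)(C)C(C)(C)C)[C@@H]1O
F2 | step 8 | chlorosulfite of F1 | CC1(C)[C@@H](Br)C[C@H](Cl)/C(=C\CO[Si](C)(C)C(C)(C)C)[C@@H]1OS(Cl)=O
F3 | step 6 | (3S,5S)-5-bromo-3-chloro-2-[2-(tert-butyldimethylsilyloxy)-1-hydroxyethyl]-6,6-dimethylcyclohexan-1-one (epimers at C2 and the carbinol carbon) | CC1(C)[C@@H](Br)C[C@H](Cl)C(C(O)CO[Si](C)(C)C(C)(C)C)C1=O
F4 | step 6 | mesylate of F3 | CC1(C)[C@@H](Br)C[C@H](Cl)C(C(OS(C)(=O)=O)CO[Si](C)(C)C(C)(C)C)C1=O
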